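## Analysis of the target

The target is a 3,4-dihydronaphthalen-1(2H)-one. Ring A is a benzene ring with hydroxyls at C6 and C8; ring B holds the C1 ketone, a C2 methylene, a tertiary carbinol at C3 that also bears a methyl group, and a methine at C4. C4 carries an aroyl group whose benzene ring (ring C) has hydroxyls ortho and para to the carbonyl and, at the other ortho position, a methylene bridge to C6 of a 4-hydroxy-2-pyranone (ring D). There are two adjacent stereocentres, C3 (R) and C4 (S), with the C3 hydroxyl and the C4 aroyl group on the same face of ring B. C4 lies between ring A and a ketone and is epimerisable, so only C3 has to be set absolutely and C4 can follow it. The C3 hydroxyl is β to both ketones: loss of water aromatises ring B to a naphthol, and retro-aldol cleavage of C3–C4 gives an achiral triketone, so strong acid and strong base both threaten the compound and its optical purity. Five phenolic or enolic hydroxyls and a base-labile, electrophilic pyranone add a protecting-group problem. The difficulty is to build a fully substituted, oxygenated carbon next to a crowded, doubly activated methine and to finish near neutrality. The route rests on one pattern: C2, C3, the C3 methyl and the C3 oxygen form an acetoacetic acid unit once a carboxyl is added at C2, and C4 is the α-carbon of the aroyl ketone on ring A, whose ortho carbon C8a carries C1. A C4 enolate can therefore add to C3 of an acetoacetate enol ether, and the C2 enolate so formed can be acylated by an ester at C8a.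

## Retrosynthetic reasoning

Target 24 is traced back to its pentabenzyl ether 23 by cutting the five O–benzyl bonds. Benzyl is chosen because hydrogenolysis is neutral, which the tertiary β-hydroxy ketone needs in the last step.

Ketol 23 is traced back to tricyclic acetal 21 by adding a carboxyl at C2 (β-keto acid 22) and tying it to the C3 oxygen through a tert-butyl acetal. This makes C2 a β-keto lactone carbon, the natural product of a Dieckmann closure, and locks the C3 oxygen so that neither dehydration nor retro-aldol cleavage is possible while it is in place.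

Acetal 21 is cut at the bond between ring C and the pyranone methylene, giving aryl bromide 16 and benzyloxypyranone 18, joined forward by a Negishi coupling through zinc reagent 20. The cut is placed here because the pyranone is acidic and electrophilic and would not pass through the enolate chemistry of the annulation, whereas a bromine atom does. The coupling is placed before the acetal is opened so that no metal alkoxide of the free aldol is ever formed.

Bromide 16 is cut at C3–C4 and C1–C2, giving deoxybenzoin ester 13 and dioxinone 4. This is the key disconnection. It removes ring B, both stereocentres and two C–C bonds at once, and all carbons arrive at their final oxidation level. Forward, the C4 enolate 14 must add to the β-carbon of 4 on the face away from the tert-butyl group, and the adduct 15 must close onto the ortho ester before it reverts.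

Ester 13 is cut at the C4–C(aroyl) bond, giving toluate 6 (through its benzylic anion 12) and acid chloride 11. A C-acylation of a lithiated ortho-toluate is a standard way to such keto esters and uses no Lewis acid. The other possible cut, between the ketone and ring C (a Friedel–Crafts acylation of 7), is kept only as a fallback, because it needs a Lewis acid in the presence of four benzyl ethers.

Acid chloride 11 goes back through acid 10 and aldehyde 9 to bromoarene 7. The formyl group enters next to bromine, para to one benzyloxy group and ortho to the other, which is the normal site for 3,5-dialkoxy halobenzenes.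

Toluate 6 comes from methyl orsellinate 5 by benzylation, and pyranone 18 from 4-hydroxy-6-methyl-2-pyranone 17 by O-benzylation.

Dioxinone 4 goes back through the saturated cis-dioxanone 2 to (R)-3-hydroxybutanoic acid 1. The carbinol centre of 1 sets the acetal carbon and is then removed by dehydrogenation, so the acetal carbon is left as the only stereocentre and later sets C3.

## Alternatives that were turned down

Alternative 1: Ring B is cut at the C1–C8a bond. The precursor is δ-lactone A2, in which the C1 carboxyl is esterified by the oxygen on the future aroyl carbon, C3 is a triethylsilyl ether and ring A carries bromine where C8a is to be acylated. Forward, bromine–lithium exchange on A2 is followed by attack of the aryllithium on the lactone carbonyl (a Parham-type cyclisation); the carbocycle closes as the lactone opens, giving tetralone A1 with a free benzylic carbinol.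
- For: the closure is intramolecular and irreversible and does not touch C3 or C4. On the certainty of the ring-forming event it is stronger than the annulation chosen here.
- Against: A2 holds three contiguous stereocentres, one of them the quaternary carbinol, which must each be set beforehand. One of them is destroyed when the carbinol is oxidised, and C4 becomes epimerisable at that point anyway. The organolithium can also enolise the lactone at C2. After the key step the carbinol must still be oxidised and the silyloxyethyl arm on ring C turned into the pyranonylmethyl group over several steps.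
- Comparison: the chosen route gives up the safe closure but obtains ring B, both C–C bonds and C3 in one step from 13 and 4, and roughly halves the step count.

Alternative 2: The cis ketol is masked as an isoxazoline, so the cuts are the C4–C(aroyl) bond and the C3–O bond. The partners are dihydronaphthalene A4 (C3=C4 alkene, C3 methyl, C1 as a silyl-protected carbinol) and the doubly ortho-substituted aryl nitrile oxide A5 of ring C, which carries a methoxycarbonylmethyl arm. The forward step is a 1,3-dipolar cycloaddition giving ring-fused isoxazoline A3; N–O cleavage and imine hydrolysis would later free the β-hydroxy ketone.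
- For: the cycloaddition is suprafacial, so the cis arrangement of the C3 oxygen and the C4 acyl group follows from the mechanism and not from equilibration. The hindered dipole resists dimerisation. The isoxazoline protects the aldol against dehydration and retro-aldol cleavage over many steps; on this point it is stronger than the chosen route, where the free ketol exists only in the last two steps but is then unprotected.
- Against: the alkene is trisubstituted and styrene-like, so the steric preference (oxygen to the more substituted C3) and the electronic preference (oxygen to the aryl-bearing C4) oppose each other and the regiochemistry is not secure. The face is controlled only by the remote C1 silyl ether, which must first be made enantiopure. C1 must be oxidised and the pyranone built from the ester arm afterwards. A doubly ortho-substituted dipole should react slowly with a trisubstituted alkene.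
- Comparison: the chosen route sets C3 from a two-step chiral building block with a known facial bias and has no regiochemical question, at the price of a less certain C–C bond formation.

Alternative 3: The cut is at C1–C2. Precursor A7 carries a 1,3-dithian-2-yl group on ring A as a masked C1 acyl anion and a 2,2-disubstituted epoxide spanning C2 and C3, next to a C4 methine that already bears the silyl-protected carbinol of ring C. Deprotonation of the dithiane and 6-exo-tet attack on the epoxide methylene close ring B and give tetralin A6, with the tertiary alcohol free and C1 as a dithiane.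
- For: C3 comes from a reliable asymmetric epoxidation and is not involved in the bond-forming event, and the closure is irreversible. On the security of the C3 configuration it is at least as strong as the chosen route.
- Against: the dithiane anion sits between two ortho substituents and must attack a neopentyl-type carbon next to a quaternary centre. A7 again needs three stereocentres, with C4 set at a stage where it cannot equilibrate. After the key step C1 must be unmasked, the carbinol oxidised and the pyranone built from the silyloxyethyl arm, which makes this the longest sequence of the four.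
- Comparison: the chosen route reaches the same ring with C1 already a ketone and needs no umpolung and no late oxidation.

Key step: step 8

Remark: C4 keeps an acidic proton between ring A and the aroyl carbonyl, so its configuration is taken to follow C3 by equilibration to the epimer with the aroyl group trans to the C3 methyl group (cis to the C3 oxygen), which is the target arrangement.

## Route

Step 1
Reactants: 1 (R)-3-hydroxybutanoic acid
Product: 2 (2R,6R)-2-tert-butyl-6-methyl-1,3-dioxan-4-one (cis)
Conditions: tBuCHO (2 equiv), TsOH·H2O (cat.), CH2Cl2, reflux, water separator; crystallisation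
Reagents that add atoms: pivalaldehyde, CC(C)(C)C=O
Why: Acid-catalysed acetalisation under thermodynamic control; the chair with tert-butyl and methyl both equatorial is favoured, so the carbinol centre of 1 sets the acetal carbon as 2R, and crystallisation should remove the minor trans isomer.

Step 2
Reactants: 2 (2R,6R)-2-tert-butyl-6-methyl-1,3-dioxan-4-one
Product: 4 (R)-2-tert-butyl-6-methyl-4H-1,3-dioxin-4-one, via 6-bromo dioxanone 3 (not isolated)
Conditions: NBS (1.1 equiv), AIBN (cat.), CCl4 (or PhCF3), reflux; then Et3N (1.5 equiv), 0 °C to rt
Reagents that add atoms: none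
Why: Radical bromination at the tertiary C6–H next to the ring oxygen gives an α-bromo ether, which loses HBr toward C5 with triethylamine to form the enol ether double bond. The acetal carbon is not touched and remains as the only stereocentre.

Step 3
Reactants: 5 methyl 2,4-dihydroxy-6-methylbenzoate (methyl orsellinate)
Product: 6 methyl 2,4-bis(benzyloxy)-6-methylbenzoate
Conditions: BnBr (2.5 equiv), K2CO3 (3 equiv), KI (cat.), DMF, 70 °C
Reagents that add atoms: benzyl bromide, BrCc1ccccc1
Why: Williamson etherification of both phenols; heating is needed for the hydroxyl that is hydrogen-bonded to the ester.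

Step 4
Reactants: 7 1-bromo-3,5-bis(benzyloxy)benzene
Product: 9 2-bromo-4,6-bis(benzyloxy)benzaldehyde, via aryl iminium salt 8 (not isolated)
Conditions: POCl3 (2 equiv), DMF, 0 to 75 °C; then aq. NaOAc
Reagents that add atoms: N,N-dimethylformamide, CN(C)C=O; water, O
Why: Vilsmeier–Haack formylation. The chloroiminium ion should attack the position para to one benzyloxy group and ortho to the other (next to bromine) and not the position flanked by both ethers, as is usual for 3,5-dialkoxy halobenzenes.

Step 5
Reactants: 9 2-bromo-4,6-bis(benzyloxy)benzaldehyde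
Product: 10 2-bromo-4,6-bis(benzyloxy)benzoic acid
Conditions: NaClO2, NaH2PO4, 2-methyl-2-butene, tBuOH–THF–H2O, rt
Reagents that add atoms: sodium chlorite, [Na+].[O-]Cl=O
Why: Pinnick oxidation; the alkene scavenges hypochlorous acid so the electron-rich ring and the benzyl ethers are not chlorinated.

Step 6
Reactants: 10 2-bromo-4,6-bis(benzyloxy)benzoic acid
Product: 11 2-bromo-4,6-bis(benzyloxy)benzoyl chloride
Conditions: (COCl)2 (1.5 equiv), DMF (cat.), CH2Cl2, 0 °C to rt; evaporate, use crude
Reagents that add atoms: oxalyl chloride, O=C(Cl)C(=O)Cl
Why: Standard acid chloride formation under neutral conditions that leave the benzyl ethers intact; a doubly ortho-substituted aroyl group needs this level of activation for the next step.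

Step 7
Reactants: 6 methyl 2,4-bis(benzyloxy)-6-methylbenzoate; 11 2-bromo-4,6-bis(benzyloxy)benzoyl chloride
Product: 13 methyl 2,4-bis(benzyloxy)-6-{2-[2,4-bis(benzyloxy)-6-bromophenyl]-2-oxoethyl}benzoate, via lithiated toluate 12 (not isolated)
Conditions: 6 (2.1 equiv), LiN(iPr)2 (2.1 equiv), THF, −78 °C; 11 (1.0 equiv), THF, −78 °C; AcOH, −78 °C
Reagents that add atoms: none
Why: Claisen-type C-acylation of a laterally lithiated ortho-toluate. The second equivalent of 12 deprotonates the acidic product, which protects the ketone from a second attack and returns one equivalent of 6. The cold acetic acid quench should prevent lactonisation to the isocoumarin.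

Step 8
Reactants: 13 methyl 2,4-bis(benzyloxy)-6-{2-[2,4-bis(benzyloxy)-6-bromophenyl]-2-oxoethyl}benzoate; 4 (R)-2-tert-butyl-6-methyl-4H-1,3-dioxin-4-one
Product: 16 (2R,10S,10aS)-6,8-bis(benzyloxy)-10-[2,4-bis(benzyloxy)-6-bromobenzoyl]-2-tert-butyl-5-hydroxy-10a-methyl-10,10a-dihydro-4H-naphtho[2,3-d][1,3]dioxin-4-one, via lithium enolate 14 (not isolated), via Michael adduct 15 (not isolated)
Conditions: LiN(iPr)2 (1.05 equiv), THF, −78 °C; 4 (1.5 equiv), −78 to 0 °C; AcOH, −78 °C
Reagents that add atoms: none
Why: Proposed new method: a ketone enolate has not been shown as the donor in a Michael–Dieckmann annulation onto this dioxinone; the closest known reactions are the Staunton–Weinreb annulation of lithiated ortho-toluates with β-alkoxy unsaturated lactones and the conjugate addition of cuprates to 4, which enter trans to the tert-butyl group. The base removes the doubly activated C4 proton of 13 to give enolate 14, which adds through carbon to the β-carbon of 4 to give lactone enolate 15. This addition is expected to be uphill, because a stabilised ketone enolate is exchanged for a lactone enolate at a fully substituted carbon, so it must be pulled forward by the ring closure: the α-carbon of 15 attacks the neighbouring methyl ester in a 6-(enolexo)-exo-trig Dieckmann condensation that closes ring B, and loss of methoxide followed by deprotonation of the β-keto lactone makes the sequence irreversible. C3 is controlled by the acetal carbon of 4: the tert-butyl group shields one face of the sofa-shaped ring, the enolate enters from the other, and the methyl group ends cis to tert-butyl, which with the (R)-acetal is the target configuration. C4 is not fixed kinetically; its proton stays acidic in the product, and it should settle with the aroyl group pseudo-axial, away from the peri hydrogen at C5 and trans to the C3 methyl group. The step needs carbon and not oxygen reactivity of 14 toward its own ester; O-acylation to an isocoumarin should be reversed by the methoxide it releases, whereas the Dieckmann product is withdrawn as a stable enolate. It also needs the acetal to survive in 15; β-elimination of the ring oxygen should be slow because the C3–O bond lies near the plane of the enolate and overlaps poorly with its π system.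

Step 9
Reactants: 17 4-hydroxy-6-methyl-2H-pyran-2-one
Product: 18 4-(benzyloxy)-6-methyl-2H-pyran-2-one
Conditions: BnOH (1.2 equiv), PPh3, DIAD, THF, 0 °C to rt
Reagents that add atoms: benzyl alcohol, OCc1ccccc1
Why: Mitsunobu O-alkylation of the acidic 4-hydroxyl, which avoids the C3-benzylation that alkyl halides and base can give with this ambident pyranone.

Step 10
Reactants: 16 tricyclic bromide (key-step product); 18 4-(benzyloxy)-6-methyl-2H-pyran-2-one
Product: 21 (2R,10S,10aS)-6,8-bis(benzyloxy)-10-[2,4-bis(benzyloxy)-6-{[4-(benzyloxy)-2-oxo-2H-pyran-6-yl]methyl}benzoyl]-2-tert-butyl-5-hydroxy-10a-methyl-10,10a-dihydro-4H-naphtho[2,3-d][1,3]dioxin-4-one, via lithiated pyranone 19 (not isolated), via pyranonylmethylzinc chloride 20 (not isolated)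
Conditions: 18 (2 equiv), LiN(SiMe3)2 (2 equiv), THF, −78 °C; ZnCl2 (2.2 equiv), −78 to 0 °C; 16 pretreated with LiN(SiMe3)2 (1.0 equiv); Pd(OAc)2 (5 mol %), 2-dicyclohexylphosphino-2′,6′-dimethoxybiphenyl (10 mol %), THF, 25 to 45 °C; aq. NH4Cl
Reagents that add atoms: none
Why: Lateral metalation of the vinylogous 6-methyl group, transmetalation to zinc and Negishi coupling of the benzylic-type zinc reagent with the aryl bromide. The enol of 16 is neutralised first so that it does not consume 20, and the acetal keeps the C3 oxygen masked, so no metal alkoxide of the aldol can form and undergo retro-aldol cleavage.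

Step 11
Reactants: 21 tricyclic acetal bearing the pyranonylmethyl group
Product: 23 (3R,4S)-6,8-bis(benzyloxy)-4-[2,4-bis(benzyloxy)-6-{[4-(benzyloxy)-2-oxo-2H-pyran-6-yl]methyl}benzoyl]-3-hydroxy-3-methyl-3,4-dihydronaphthalen-1(2H)-one, via β-keto acid 22 (not isolated)
Conditions: CF3CO2H–H2O–THF (1:2:10), 25 °C, then 40 °C
Reagents that add atoms: none
Why: Hydrolysis of the acylal releases the tertiary alcohol, pivalaldehyde and a β-keto acid, which decarboxylates through its cyclic transition state on gentle warming. Aryl benzyl ethers tolerate dilute acid, and partial loss of the pyranone benzyl group would be harmless because it is removed in the next step.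

Step 12
Reactants: 23 pentabenzyl ketol
Product: 24 (3R,4S)-4-{2,4-dihydroxy-6-[(4-hydroxy-2-oxo-2H-pyran-6-yl)methyl]benzoyl}-3,6,8-trihydroxy-3-methyl-3,4-dihydronaphthalen-1(2H)-one (CNP0197349.1)
Conditions: H2 (1 atm), 10% Pd/C, EtOAc–MeOH, 25 °C, stopped at full conversion
Reagents that add atoms: none
Why: Hydrogenolysis of the four aryl benzyl ethers and the pyranone benzyl ether under neutral conditions that spare the tertiary β-hydroxy ketone. Both ketones are hindered, conjugated aryl ketones and should resist reduction at atmospheric pressure.

## Compound list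

1 | (R)-3-hydroxybutanoic acid | C[C@@H](O)CC(=O)O | starting material
2 | (2R,6R)-2-tert-butyl-6-methyl-1,3-dioxan-4-one (cis) | C[C@@H]1CC(=O)O[C@H](C(C)(C)C)O1 | intermediate
3 | 6-bromo-2-tert-butyl-6-methyl-1,3-dioxan-4-one, acetal carbon as in 2, both C6 epimers (not isolated) | CC1(Br)CC(=O)O[C@H](C(C)(C)C)O1 | intermediate
4 | (R)-2-tert-butyl-6-methyl-4H-1,3-dioxin-4-one | CC1=CC(=O)O[C@H](C(C)(C)C)O1 | intermediate
5 | methyl 2,4-dihydroxy-6-methylbenzoate (methyl orsellinate) | COC(=O)c1c(C)cc(O)cc1O | starting material
6 | methyl 2,4-bis(benzyloxy)-6-methylbenzoate | COC(=O)c1c(C)cc(OCc2ccccc2)cc1OCc1ccccc1 | intermediate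
7 | 1-bromo-3,5-bis(benzyloxy)benzene | Brc1cc(OCc2ccccc2)cc(OCc2ccccc2)c1 | starting material
8 | N-{[2-bromo-4,6-bis(benzyloxy)phenyl]methylidene}-N-methylmethanaminium dichlorophosphate (not isolated) | C[N+](C)=Cc1c(Br)cc(OCc2ccccc2)cc1OCc1ccccc1.[O-]P(=O)(Cl)Cl | intermediate
9 | 2-bromo-4,6-bis(benzyloxy)benzaldehyde | O=Cc1c(Br)cc(OCc2ccccc2)cc1OCc1ccccc1 | intermediate
10 | 2-bromo-4,6-bis(benzyloxy)benzoic acid | OC(=O)c1c(Br)cc(OCc2ccccc2)cc1OCc1ccccc1 | intermediate
11 | 2-bromo-4,6-bis(benzyloxy)benzoyl chloride | ClC(=O)c1c(Br)cc(OCc2ccccc2)cc1OCc1ccccc1 | intermediate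
12 | [3,5-bis(benzyloxy)-2-(methoxycarbonyl)phenyl]methyllithium (not isolated) | [Li]Cc1cc(OCc2ccccc2)cc(OCc2ccccc2)c1C(=O)OC | intermediate
13 | methyl 2,4-bis(benzyloxy)-6-{2-[2,4-bis(benzyloxy)-6-bromophenyl]-2-oxoethyl}benzoate | COC(=O)c1c(OCc2ccccc2)cc(OCc2ccccc2)cc1CC(=O)c1c(OCc2ccccc2)cc(OCc2ccccc2)cc1Br | intermediate
14 | lithium (Z)-enolate of 13 (not isolated) | COC(=O)c1c(OCc2ccccc2)cc(OCc2ccccc2)cc1/C=C(\O[Li])c1c(OCc2ccccc2)cc(OCc2ccccc2)cc1Br | intermediate
15 | Michael adduct as its lithium lactone enolate: 2-tert-butyl-6-methyl-1,3-dioxan-4-one enolate with the C6 substituent CH(aryl)(aroyl) trans to tert-butyl (not isolated) | C[C@]1(O[C@@H](C(C)(C)C)OC(O[Li])=C1)[C@H](c1cc(OCc2ccccc2)cc(OCc2ccccc2)c1C(=O)OC)C(=O)c1c(OCc2ccccc2)cc(OCc2ccccc2)cc1Br | intermediate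
16 | (2R,10S,10aS)-6,8-bis(benzyloxy)-10-[2,4-bis(benzyloxy)-6-bromobenzoyl]-2-tert-butyl-5-hydroxy-10a-methyl-10,10a-dihydro-4H-naphtho[2,3-d][1,3]dioxin-4-one (enol form) | C[C@@]12O[C@@H](C(C)(C)C)OC(=O)C1=C(O)c1c(OCc3ccccc3)cc(OCc3ccccc3)cc1[C@@H]2C(=O)c1c(OCc2ccccc2)cc(OCc2ccccc2)cc1Br | intermediate
17 | 4-hydroxy-6-methyl-2H-pyran-2-one | Cc1cc(O)cc(=O)o1 | starting material
18 | 4-(benzyloxy)-6-methyl-2H-pyran-2-one | Cc1cc(OCc2ccccc2)cc(=O)o1 | intermediate
19 | {[4-(benzyloxy)-2-oxo-2H-pyran-6-yl]methyl}lithium (not isolated) | [Li]Cc1cc(OCc2ccccc2)cc(=O)o1 | intermediate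
20 | {[4-(benzyloxy)-2-oxo-2H-pyran-6-yl]methyl}zinc chloride (not isolated) | Cl[Zn]Cc1cc(OCc2ccccc2)cc(=O)o1 | intermediate
21 | (2R,10S,10aS)-6,8-bis(benzyloxy)-10-[2,4-bis(benzyloxy)-6-{[4-(benzyloxy)-2-oxo-2H-pyran-6-yl]methyl}benzoyl]-2-tert-butyl-5-hydroxy-10a-methyl-10,10a-dihydro-4H-naphtho[2,3-d][1,3]dioxin-4-one | C[C@@]12O[C@@H](C(C)(C)C)OC(=O)C1=C(O)c1c(OCc3ccccc3)cc(OCc3ccccc3)cc1[C@@H]2C(=O)c1c(OCc2ccccc2)cc(OCc2ccccc2)cc1Cc1cc(OCc2ccccc2)cc(=O)o1 | intermediate
22 | 2-carboxylic acid of 23 (β-keto acid; C3 and C4 as in 23, C2 unassigned; not isolated) | C[C@@]1(O)C(C(=O)O)C(=O)c2c(OCc3ccccc3)cc(OCc3ccccc3)cc2[C@@H]1C(=O)c1c(OCc2ccccc2)cc(OCc2ccccc2)cc1Cc1cc(OCc2ccccc2)cc(=O)o1 | intermediate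
23 | (3R,4S)-6,8-bis(benzyloxy)-4-[2,4-bis(benzyloxy)-6-{[4-(benzyloxy)-2-oxo-2H-pyran-6-yl]methyl}benzoyl]-3-hydroxy-3-methyl-3,4-dihydronaphthalen-1(2H)-one | C[C@@]1(O)CC(=O)c2c(OCc3ccccc3)cc(OCc3ccccc3)cc2[C@@H]1C(=O)c1c(OCc2ccccc2)cc(OCc2ccccc2)cc1Cc1cc(OCc2ccccc2)cc(=O)o1 | intermediate
24 | (3R,4S)-4-{2,4-dihydroxy-6-[(4-hydroxy-2-oxo-2H-pyran-6-yl)methyl]benzoyl}-3,6,8-trihydroxy-3-methyl-3,4-dihydronaphthalen-1(2H)-one | C[C@@]1(O)CC(=O)c2c(O)cc(O)cc2[C@@H]1C(=O)c1c(O)cc(O)cc1Cc1cc(O)cc(=O)o1 | target

## Step count and least certain steps

Total step count: 12. Longest linear sequence: 8 steps (from 7 through steps 4, 5, 6, 7, 8, 10, 11 and 12).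

**Step 8 (key step, proposed new method).** The most likely failure is that the conjugate addition does not advance: the stabilised enolate reverts from the adduct faster than the adduct cyclises, so the starting materials are returned. On longer warming the enolate may be diverted by attack at the lactone carbonyl of the dioxinone, or the adduct may lose its acetal by β-elimination. Weak facial selectivity at C3 is a lesser risk.

The fallback uses known chemistry, sets out from 13 and comes back at 23:
- Acid-catalysed enol lactonisation of 13 (TsOH, toluene, 80 °C) gives 6,8-bis(benzyloxy)-3-[2,4-bis(benzyloxy)-6-bromophenyl]-1H-isochromen-1-one F1.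
- The lithium enolate of acetone (2.2 equiv, THF, −78 °C) opens the enol lactone by C-acylation and gives bromo triketone F2.
- Negishi coupling of F2 with 20 (extra equivalents to cover the acidic diketone and ketone protons) gives pyranone-bearing triketone F3.
- A mild amine base (catalytic DBU, CH2Cl2, 0 °C) closes ring B by the biomimetic aldol addition of C4 to the methyl ketone. The hindered diaryl-type ketone is a poor competing acceptor, and the cis-ketol is expected as the more stable isomer. The product is a racemate, 23 together with its mirror-image ketol F4.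
- Preparative chromatography on a chiral stationary phase separates the two and returns 23.

The fallback gives up absolute control and half of the material.

**Step 7.** C-acylation by the doubly ortho-substituted acid chloride may be slow, which lets the toluate anion condense with the ester of a second molecule, or the keto ester may lactonise to the isocoumarin during work-up. The fallback sets out from 6 and 7 and comes back at 13. Lithiated toluate 12 is carboxylated with carbon dioxide to give 2-[3,5-bis(benzyloxy)-2-(methoxycarbonyl)phenyl]acetic acid F5. Oxalyl chloride converts it into arylacetyl chloride F6, and Friedel–Crafts acylation of 7 (SnCl4, CH2Cl2, −20 °C), at the same ring position that the Vilsmeier step uses, gives 13.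

**Step 10.** Protonation of the zinc reagent by residual acidic sites may outrun transmetalation, or the ambident zinc dienolate may couple through a ring carbon instead of the exocyclic methylene. The fallback reverses the polarity, sets out from 16 and 18 and comes back at 21. Miyaura borylation of 16 (B2pin2, PdCl2(dppf), KOAc, dioxane, 80 °C) gives aryl pinacol boronate F7. Lithiated pyranone 19 is quenched with 1,2-dibromotetrachloroethane to give 6-(bromomethyl)-4-(benzyloxy)-2H-pyran-2-one F8. Suzuki–Miyaura coupling of F7 with F8 (Pd(PPh3)4, K3PO4, THF–H2O, 50 °C) gives 21.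

**Step 11.** Acid may promote loss of water from the tertiary β-hydroxy ketone, with aromatisation of ring B to a naphthol, before or during decarboxylation. The fallback replaces acid-catalysed acetal hydrolysis by neutral acyl–oxygen cleavage: Me3SnOH in 1,2-dichloroethane at 60 °C opens the lactone of 21 without forming an oxocarbenium ion or a protonated tertiary alcohol, the hemiacetal releases pivalaldehyde, and work-up at pH 4 lets acid 22 decarboxylate to 23. It sets out from 21 and comes back at 23 (no new compound, F0).

**Step 12.** The pyranone double bonds or the C1 ketone may be over-reduced, or hydrogenolysis of the five ethers may stall. The fallback changes the mode of cleavage from catalytic hydrogenolysis to Lewis-acid dealkylation with a cation scavenger: BCl3 and pentamethylbenzene in CH2Cl2 at −78 °C, quenched cold with methanol. It sets out from 23 and comes back at 24 (no new compound, F0).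

## Further compounds

F1 | step 8 | 6,8-bis(benzyloxy)-3-[2,4-bis(benzyloxy)-6-bromophenyl]-1H-isochromen-1-one | O=C1OC(c2c(OCc3ccccc3)cc(OCc3ccccc3)cc2Br)=Cc2cc(OCc3ccccc3)cc(OCc3ccccc3)c21
F2 | step 8 | 1-{2,4-bis(benzyloxy)-6-[2-(2,4-bis(benzyloxy)-6-bromophenyl)-2-oxoethyl]phenyl}butane-1,3-dione | CC(=O)CC(=O)c1c(OCc2ccccc2)cc(OCc2ccccc2)cc1CC(=O)c1c(OCc2ccccc2)cc(OCc2ccccc2)cc1Br
F3 | step 8 | 1-{2,4-bis(benzyloxy)-6-[2-(2,4-bis(benzyloxy)-6-{[4-(benzyloxy)-2-oxo-2H-pyran-6-yl]methyl}phenyl)-2-oxoethyl]phenyl}butane-1,3-dione | CC(=O)CC(=O)c1c(OCc2ccccc2)cc(OCc2ccccc2)cc1CC(=O)c1c(OCc2ccccc2)cc(OCc2ccccc2)cc1Cc1cc(OCc2ccccc2)cc(=O)o1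
F4 | step 8 | (3S,4R)-enantiomer of 23, formed with 23 as the racemate | C[C@]1(O)CC(=O)c2c(OCc3ccccc3)cc(OCc3ccccc3)cc2[C@H]1C(=O)c1c(OCc2ccccc2)cc(OCc2ccccc2)cc1Cc1cc(OCc2ccccc2)cc(=O)o1
F5 | step 7 | 2-[3,5-bis(benzyloxy)-2-(methoxycarbonyl)phenyl]acetic acid | COC(=O)c1c(OCc2ccccc2)cc(OCc2ccccc2)cc1CC(=O)O
F6 | step 7 | methyl 2,4-bis(benzyloxy)-6-(2-chloro-2-oxoethyl)benzoate | COC(=O)c1c(OCc2ccccc2)cc(OCc2ccccc2)cc1CC(=O)Cl
F7 | step 10 | pinacol boronate of 16 (bromine replaced by 4,4,5,5-tetramethyl-1,3,2-dioxaborolan-2-yl; stereocentres as in 16) | C[C@@]12O[C@@H](C(C)(C)C)OC(=O)C1=C(O)c1c(OCc3ccccc3)cc(OCc3ccccc3)cc1[C@@H]2C(=O)c1c(OCc2ccccc2)cc(OCc2ccccc2)cc1B1OC(C)(C)C(C)(C)O1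
F8 | step 10 | 6-(bromomethyl)-4-(benzyloxy)-2H-pyran-2-one | BrCc1cc(OCc2ccccc2)cc(=O)o1
F0 | step 11 | none | none
F0 | step 12 | none | none
A1 | alternative 1 | tetralone with C3 triethylsilyl ether and free benzylic carbinol at the future aroyl carbon | C[C@@]1(O[Si](CC)(CC)CC)CC(=O)c2c(OCc3ccccc3)cc(OCc3ccccc3)cc2[C@@H]1[C@@H](O)c1c(OCc2ccccc2)cc(OCc2ccccc2)cc1CCO[Si](C)(C)C(C)(C)C
A2 | alternative 1 | δ-lactone: 5-[3,5-bis(benzyloxy)-2-bromophenyl]-6-{2,4-bis(benzyloxy)-6-[2-(tert-butyldimethylsilyloxy)ethyl]phenyl}-4-methyl-4-(triethylsilyloxy)tetrahydro-2H-pyran-2-one, stereocentres as in A1 | C[C@@]1(O[Si](CC)(CC)CC)CC(=O)O[C@@H](c2c(OCc3ccccc3)cc(OCc3ccccc3)cc2CCO[Si](C)(C)C(C)(C)C)[C@H]1c1cc(OCc2ccccc2)cc(OCc2ccccc2)c1Br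
A3 | alternative 2 | ring-fused isoxazoline masking the cis ketol, C1 as tert-butyldimethylsilyl ether | C[C@@]1(ON=C3c4c(OCc5ccccc5)cc(OCc5ccccc5)cc4CC(=O)OC)C[C@@H](O[Si](C)(C)C(C)(C)C)c2c(OCc5ccccc5)cc(OCc5ccccc5)cc2[C@@H]13
A4 | alternative 2 | (1R)-6,8-bis(benzyloxy)-1-(tert-butyldimethylsilyloxy)-3-methyl-1,2-dihydronaphthalene | CC1=Cc2cc(OCc3ccccc3)cc(OCc3ccccc3)c2[C@H](O[Si](C)(C)C(C)(C)C)C1
A5 | alternative 2 | 2,4-bis(benzyloxy)-6-(2-methoxy-2-oxoethyl)benzonitrile oxide | [O-][N+]#Cc1c(OCc2ccccc2)cc(OCc2ccccc2)cc1CC(=O)OC
A6 | alternative 3 | tetralin with C1 as 1,3-dithiane, free C3 tertiary alcohol and silyl-protected carbinol at the future aroyl carbon | C[C@@]1(O)CC2(SCCCS2)c2c(OCc3ccccc3)cc(OCc3ccccc3)cc2[C@@H]1[C@@H](O[Si](C)(C)C(C)(C)C)c1c(OCc2ccccc2)cc(OCc2ccccc2)cc1CCO[Si](C)(C)C(C)(C)C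
A7 | alternative 3 | open-chain precursor with a 2-methyloxiran-2-yl group at C3 and a 1,3-dithian-2-yl group on ring A, stereocentres as in A6 | C[C@@]1(CO1)[C@H](c1cc(OCc2ccccc2)cc(OCc2ccccc2)c1C1SCCCS1)[C@@H](O[Si](C)(C)C(C)(C)C)c1c(OCc2ccccc2)cc(OCc2ccccc2)cc1CCO[Si](C)(C)C(C)(C)C
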